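## Retrosynthetic overview

- Ring numbering: C1 (carbonyl beside the chain), C2 (chain), C3 (OH), C4 (carbonyl), C5 (CH3), C6 (OCH3); chain C1' to C14'. The strategy rests on the C3 oxygen being ortho to C2 in each ring: an O-allyl group on that oxygen delivers C1'–C3' to C2 by a [3,3] shift and leaves a terminal alkene.
- The 14-carbon chain is therefore cut at C2'–C3' and C12'–C13', giving two identical allyl arene acetates and dodeca-1,11-diene, joined by two-directional cross-metathesis.
- Each quinone is unmasked late from a 1,4,6-trimethoxy-3-acetoxy arene: hydrogenation, oxidative demethylation at C1/C4, then acetate removal. The acetate keeps C3–O distinct from C6–OCH3.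
- The allyl arene comes from 1,2,4-trimethoxybenzene by C-methylation, formylation, Dakin-type oxidation, O-allylation, Claisen rearrangement and acetylation.
- No ring is formed in the route; both six-membered rings come from the starting arene.

Key step: step 7

Remark: the target has no stereocentre. The cross-metathesis product is drawn as the E,E isomer; an E/Z mixture is expected and acceptable because the alkenes are hydrogenated in the next step.

## Route

Step 1
Reactants: 1 1,2,4-trimethoxybenzene
Product: 3 1,2,4-trimethoxy-3-methylbenzene, via 2,3,6-trimethoxyphenyllithium 2 (not isolated)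
Conditions: n-BuLi, TMEDA, THF, 0 °C to rt; then MeI, −78 °C to rt
Reagents that add atoms: iodomethane, CI
Why: Directed ortho-metalation removes the ring proton flanked by two methoxy groups (the future C5), and the aryllithium is methylated by SN2 attack on iodomethane.

Step 2
Reactants: 3 1,2,4-trimethoxy-3-methylbenzene
Product: 5 2,4,5-trimethoxy-3-methylbenzaldehyde, via chloro(methoxy)methylarene 4 (not isolated)
Conditions: Cl2CHOMe, TiCl4, CH2Cl2, −10 to 0 °C; then ice-water
Reagents that add atoms: dichloromethyl methyl ether, COC(Cl)Cl; water, O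
Why: Rieche formylation (Friedel–Crafts type) should attack the free position that is ortho to one methoxy group and para to another, the other free position having only one ortho methoxy group, and aqueous work-up hydrolyses the α-chloro ether to the aldehyde.

Step 3
Reactants: 5 2,4,5-trimethoxy-3-methylbenzaldehyde
Product: 7 2,4,5-trimethoxy-3-methylphenol, via aryl formate 6 (not isolated)
Conditions: mCPBA, CH2Cl2, 0 °C to rt; NaHCO3 wash; then Et3N (cat.), MeOH, rt
Reagents that add atoms: 3-chloroperoxybenzoic acid, OOC(=O)c1cccc(Cl)c1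
Why: Baeyer–Villiger (Dakin-type) oxidation with migration of the electron-rich aryl group gives the formate, which base-catalysed methanolysis cleaves to the phenol.

Step 4
Reactants: 7 2,4,5-trimethoxy-3-methylphenol; 8 allyl bromide
Product: 9 1,2,4-trimethoxy-3-methyl-5-(prop-2-en-1-yloxy)benzene
Conditions: K2CO3, acetone, reflux
Reagents that add atoms: none
Why: Williamson ether synthesis, SN2 displacement of the primary allylic bromide by the phenoxide.

Step 5
Reactants: 9 1,2,4-trimethoxy-3-methyl-5-(prop-2-en-1-yloxy)benzene
Product: 11 2-allyl-3,4,6-trimethoxy-5-methylphenol, via 6-allylcyclohexadienone 10 (not isolated)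
Conditions: N,N-diethylaniline, 195 °C, argon
Reagents that add atoms: none
Why: Aromatic Claisen rearrangement ([3,3]-sigmatropic shift) can end only at the single unsubstituted ortho carbon (the future C2), and the dienone tautomerises to the phenol.

Step 6
Reactants: 11 2-allyl-3,4,6-trimethoxy-5-methylphenol
Product: 12 2-allyl-3,4,6-trimethoxy-5-methylphenyl acetate
Conditions: Ac2O, pyridine, DMAP (cat.), CH2Cl2, rt
Reagents that add atoms: acetic anhydride, CC(=O)OC(C)=O
Why: DMAP-catalysed O-acylation of the hindered phenol installs the group that masks the C3 oxygen through metathesis and ring oxidation.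

Step 7
Reactants: 12 2-allyl-3,4,6-trimethoxy-5-methylphenyl acetate (4 equiv); 13 dodeca-1,11-diene (1 equiv)
Product: 15 (2E,12E)-1,14-bis(2-acetoxy-3,5,6-trimethoxy-4-methylphenyl)tetradeca-2,12-diene, via mono-coupled diene 14 (not isolated)
Conditions: second-generation Grubbs catalyst RuCl2(=CHPh)(H2IMes)(PCy3) (H2IMes = 1,3-dimesitylimidazolidin-2-ylidene; 5 mol % per alkene), 1,4-benzoquinone (10 mol %), CH2Cl2, 40 °C, slow argon sparge
Reagents that add atoms: none
Why: RuCl2(=CHPh)(H2IMes)(PCy3) loses PCy3 and the resulting alkylidene takes each terminal alkene through [2+2] cycloaddition to a ruthenacyclobutane and cycloreversion (Chauvin cycle), so the CH2 termini of 12 and 13 leave as ethylene while C2'=C3' and C12'=C13' are formed, first in 14 and then in 15. The closest known reaction type is cross-metathesis of allylbenzenes with unhindered terminal alkenes under this catalyst, both partners being fast-homodimerising (type 1) olefins. No ring is closed and no stereocentre is created; the geometry of the two new alkenes does not matter because step 8 saturates them. The step needs cross-coupling over self-coupling, reaction at both ends of 13, and no migration of the allyl double bond into conjugation with the electron-rich ring: the fourfold excess of 12 and removal of ethylene should drive 13 through 14 to 15 while self-metathesis of 12 stays reversible, and 1,4-benzoquinone scavenges the ruthenium hydrides responsible for isomerisation. In the substrate, the C1' methylene separates the reacting carbon from the hexasubstituted ring, and the C3 oxygen is an acetate, so no free phenol binds ruthenium.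

Step 8
Reactants: 15 (2E,12E)-1,14-bis(2-acetoxy-3,5,6-trimethoxy-4-methylphenyl)tetradeca-2,12-diene
Product: 16 1,14-bis(2-acetoxy-3,5,6-trimethoxy-4-methylphenyl)tetradecane
Conditions: H2 (1 atm), 10% Pd/C, EtOAc, rt
Reagents that add atoms: none
Why: Heterogeneous catalytic hydrogenation saturates both disubstituted alkenes and erases their geometry, while aryl acetates and methyl ethers are inert.

Step 9
Reactants: 16 1,14-bis(2-acetoxy-3,5,6-trimethoxy-4-methylphenyl)tetradecane
Product: 17 1,14-bis(2-acetoxy-5-methoxy-4-methyl-3,6-dioxocyclohexa-1,4-dien-1-yl)tetradecane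
Conditions: (NH4)2Ce(NO3)6, MeCN/CH2Cl2/H2O, 0 °C
Reagents that add atoms: water, O
Why: Oxidative demethylation of a hydroquinone dimethyl ether by (NH4)2Ce(NO3)6 proceeds by single-electron oxidation to the arene radical cation and ipso attack of water at the para-related C1 and C4 methoxy carbons, giving each para-quinone with loss of methanol while the C3 acetate and C6 methoxy group stay.

Step 10
Reactants: 17 1,14-bis(2-acetoxy-5-methoxy-4-methyl-3,6-dioxocyclohexa-1,4-dien-1-yl)tetradecane
Product: 18 2,2'-(tetradecane-1,14-diyl)bis(3-hydroxy-6-methoxy-5-methylcyclohexa-2,5-diene-1,4-dione) (CNP0278640.0)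
Conditions: K2CO3, MeOH/CH2Cl2, 0 °C, argon; then 1 M HCl
Reagents that add atoms: none
Why: Methanolysis (transesterification) of the enol acetates, which behave as vinylogous anhydrides, should be fast; the quinonolate anions formed resist further attack, and every ring carbon is substituted so no conjugate addition is possible.

## Compound list

1 | 1,2,4-trimethoxybenzene | COc1ccc(OC)c(OC)c1 | starting material
2 | 2,3,6-trimethoxyphenyllithium | [Li]c1c(OC)ccc(OC)c1OC | intermediate
3 | 1,2,4-trimethoxy-3-methylbenzene | Cc1c(OC)ccc(OC)c1OC | intermediate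
4 | 1-[chloro(methoxy)methyl]-2,4,5-trimethoxy-3-methylbenzene (racemic) | COc1cc(C(Cl)OC)c(OC)c(C)c1OC | intermediate
5 | 2,4,5-trimethoxy-3-methylbenzaldehyde | COc1cc(C=O)c(OC)c(C)c1OC | intermediate
6 | 2,4,5-trimethoxy-3-methylphenyl formate | COc1cc(OC=O)c(OC)c(C)c1OC | intermediate
7 | 2,4,5-trimethoxy-3-methylphenol | COc1cc(O)c(OC)c(C)c1OC | intermediate
8 | allyl bromide (3-bromoprop-1-ene) | C=CCBr | starting material
9 | 1,2,4-trimethoxy-3-methyl-5-(prop-2-en-1-yloxy)benzene | COc1cc(OCC=C)c(OC)c(C)c1OC | intermediate
10 | 6-allyl-2,4,5-trimethoxy-3-methylcyclohexa-2,4-dien-1-one (racemic) | O=C1C(CC=C)C(OC)=C(OC)C(C)=C1OC | intermediate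
11 | 2-allyl-3,4,6-trimethoxy-5-methylphenol | COc1c(C)c(OC)c(O)c(CC=C)c1OC | intermediate
12 | 2-allyl-3,4,6-trimethoxy-5-methylphenyl acetate | COc1c(C)c(OC)c(OC(C)=O)c(CC=C)c1OC | intermediate
13 | dodeca-1,11-diene | C=CCCCCCCCCC=C | starting material
14 | 3,4,6-trimethoxy-5-methyl-2-[(2E)-trideca-2,12-dien-1-yl]phenyl acetate | COc1c(C)c(OC)c(OC(C)=O)c(C/C=C/CCCCCCCCC=C)c1OC | intermediate
15 | (2E,12E)-1,14-bis(2-acetoxy-3,5,6-trimethoxy-4-methylphenyl)tetradeca-2,12-diene | COc1c(C)c(OC)c(OC(C)=O)c(C/C=C/CCCCCCCC/C=C/Cc2c(OC(C)=O)c(OC)c(C)c(OC)c2OC)c1OC | intermediate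
16 | 1,14-bis(2-acetoxy-3,5,6-trimethoxy-4-methylphenyl)tetradecane | COc1c(C)c(OC)c(OC(C)=O)c(CCCCCCCCCCCCCCc2c(OC(C)=O)c(OC)c(C)c(OC)c2OC)c1OC | intermediate
17 | 1,14-bis(2-acetoxy-5-methoxy-4-methyl-3,6-dioxocyclohexa-1,4-dien-1-yl)tetradecane | COC1=C(C)C(=O)C(OC(C)=O)=C(CCCCCCCCCCCCCCC2=C(OC(C)=O)C(=O)C(C)=C(OC)C2=O)C1=O | intermediate
18 | 2,2'-(tetradecane-1,14-diyl)bis(3-hydroxy-6-methoxy-5-methylcyclohexa-2,5-diene-1,4-dione) | COC1=C(C)C(=O)C(O)=C(CCCCCCCCCCCCCCC2=C(O)C(=O)C(C)=C(OC)C2=O)C1=O | target

## Step count and risks

Total step count: 10. Longest linear sequence: 10 steps (1 to 18); dodeca-1,11-diene 13 and allyl bromide 8 are used as purchased.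

Steps most likely to fail:

1. Step 7. The allyl double bond may migrate into conjugation with the electron-rich ring before it couples, and the second coupling at the far end of 13 may stall, leaving statistical mixtures. Fallback: the two chain bonds are made instead as sp3–sp3 bonds (C3'–C4' and C11'–C12'). Setting out from 12, hydroboration with 9-BBN (THF, rt) should give 3,4,6-trimethoxy-5-methyl-2-[3-(9-borabicyclo[3.3.1]nonan-9-yl)propyl]phenyl acetate F1. Two equivalents of F1 are then coupled with 1,8-dibromooctane (BrCCCCCCCCBr) in an alkyl–alkyl Suzuki–Miyaura reaction (Pd(OAc)2, PCy3, K3PO4·H2O, THF, rt; 3 + 8 + 3 carbons). Any phenol freed by the base is re-acetylated with Ac2O/pyridine. This fallback comes back to the route at 16 and bypasses step 8.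

2. Step 9. The twofold oxidation may stop halfway on a lipophilic substrate that dissolves poorly in the aqueous medium, and acid-promoted loss of a C3 acetate before ring oxidation would steer that ring to the wrong C3/C6 quinone. Oxidation across the adjacent C1/C6 methoxy pair is less worrying: after acetate removal that ring would tautomerise to the same hydroxy-para-quinone, because the C2–C5 axis exchanges C1 with C3 and C6 with C4. Fallback: the ring is oxidised before the chain is built. Setting out from 12, (NH4)2Ce(NO3)6 in MeCN/H2O at 0 °C should give 4-methoxy-5-methyl-3,6-dioxo-2-(prop-2-en-1-yl)cyclohexa-1,4-dien-1-yl acetate F2. Cross-metathesis of excess F2 with 13 under RuCl2(=CHPh)(H2IMes)(PCy3) in CH2Cl2 at 40 °C gives (2E,12E)-1,14-bis(2-acetoxy-5-methoxy-4-methyl-3,6-dioxocyclohexa-1,4-dien-1-yl)tetradeca-2,12-diene F3. Hydrogenation (H2, Pd/C, EtOAc) saturates the alkenes and reduces the quinones to 1,14-bis(2-acetoxy-3,6-dihydroxy-5-methoxy-4-methylphenyl)tetradecane F4, which is re-oxidised at once with Ag2O. This fallback comes back to the route at 17.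

3. Step 5. At about 195 °C the ether may lose its allyl group, the ortho-allylphenol may cyclise onto the alkene to a dihydrobenzofuran, and the very electron-rich phenol may be oxidised by traces of air. Fallback: the allyl group is attached by cross-coupling, with no thermal rearrangement. Setting out from 7, acetylation (Ac2O, pyridine) gives 2,4,5-trimethoxy-3-methylphenyl acetate F5. Bromination at the only remaining ring position (NBS, MeCN, 0 °C) gives 2-bromo-3,4,6-trimethoxy-5-methylphenyl acetate F6. Stille coupling with allyltributylstannane (Pd(PPh3)4, toluene, 100 °C) then comes back to the route at 12, bypassing steps 4 to 6.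

## Further compounds

F1 | step 7 | 3,4,6-trimethoxy-5-methyl-2-[3-(9-borabicyclo[3.3.1]nonan-9-yl)propyl]phenyl acetate | COc1c(C)c(OC)c(OC(C)=O)c(CCCB2C3CCCC2CCC3)c1OC
F2 | step 9 | 4-methoxy-5-methyl-3,6-dioxo-2-(prop-2-en-1-yl)cyclohexa-1,4-dien-1-yl acetate | COC1=C(C)C(=O)C(OC(C)=O)=C(CC=C)C1=O
F3 | step 9 | (2E,12E)-1,14-bis(2-acetoxy-5-methoxy-4-methyl-3,6-dioxocyclohexa-1,4-dien-1-yl)tetradeca-2,12-diene | COC1=C(C)C(=O)C(OC(C)=O)=C(C/C=C/CCCCCCCC/C=C/CC2=C(OC(C)=O)C(=O)C(C)=C(OC)C2=O)C1=O
F4 | step 9 | 1,14-bis(2-acetoxy-3,6-dihydroxy-5-methoxy-4-methylphenyl)tetradecane | COc1c(C)c(O)c(OC(C)=O)c(CCCCCCCCCCCCCCc2c(OC(C)=O)c(O)c(C)c(OC)c2O)c1O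
F5 | step 5 | 2,4,5-trimethoxy-3-methylphenyl acetate | COc1cc(OC(C)=O)c(OC)c(C)c1OC
F6 | step 5 | 2-bromo-3,4,6-trimethoxy-5-methylphenyl acetate | COc1c(C)c(OC)c(OC(C)=O)c(Br)c1OC
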